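The ratio I carry through this flask is one of two logarithms: the hand ratio s, an apparent selectivity factor, is ln of the remaining fraction of left-handed substrate over ln of the remaining fraction of right-handed substrate. If each hand's rate is its own constant times c(substrate) times c(reagent), both hands share the time integral of c(reagent), so it cancels, and while no substrate changes hands, the left fraction is the right fraction raised to the power s.

| flask | left-handed substrate | right-handed substrate | reagent | racemization catalyst | added ligand | remark | time |
|---|---|---|---|---|---|---|---|
| green | 0.35 M | 0.35 M | 1.05 M | 1.3 mM | 3.4 mM | the very flask that is asked about, followed so far |  |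
| teal | 0.35 M | 0.35 M | 1.05 M | 2 mM | 3.4 mM | run made earlier |  |
| flask | 0.35 M | 0.35 M | 1.05 M | 1.3 mM | 3.4 mM |  | 2.5 d |

green run (percent of the left-handed substrate and right-handed substrate together charged)

| time / h | left-handed substrate / % | right-handed substrate / % | left-handed product / % |
|---|---|---|---|
| 3.00 | 45.8 | 48.7 | 4.2 |
| 6.00 | 43.4 | 47.6 | 7.2 |
| 10.0 | 39.4 | 45.8 | 10.6 |
| 12.0 | 37.1 | 44.3 | 13.0 |

teal run (percent of the left-handed substrate and right-handed substrate together charged)

| time / d | left-handed substrate / % | right-handed substrate / % | left-handed product / % |
|---|---|---|---|
| 0.333 | 41.0 | 46.0 | 9.0 |
| 0.833 | 31.6 | 40.8 | 19.4 |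
| 1.67 | 22.2 | 34.4 | 29.4 |
| 2.50 | 16.7 | 29.2 | 36.6 |

(standard deviation of a reading: 0.3 percentage points)

- reagent is single-handed; left-handed substrate and right-handed substrate are mirror images of each other, charged as a racemate, each of them at the stated concentration
- the numbers in the tables scatter by 0.3 percentage points (one standard deviation)
- an excess is the difference of the two amounts in percent of their sum
- an excess is below zero if the other one leads
- the handed part of reagent does not stay in what it makes, so the products of the two hands are mirror images too

- part of the left-handed substrate and right-handed substrate charged together that has reacted at 2.5 d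
- excess of left-handed product over right-handed product in the product at 2.5 d
- excess of right-handed substrate over left-handed substrate among what is left of the two at 2.5 d

In its first 3.00 h, green loses 4.2 percentage points of left-handed substrate and 1.3 points of right-handed. In teal, left-handed product overtakes left-handed substrate between 0.833 d and 1.67 d. The charge puts the level of the curves at no substrate and a third of the reagent unspent.

My reading of s is 2.47 at green's last point but 2.04 at teal's last, where left-handed substrate plus left-handed product stands 3.3 points above its charge, so substrate has been changing hands. Scaling the fall of s and that transfer by the catalyst charge, I expect a hand ratio for the flask of 2.19 and a transfer of 2.1 points.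

As an estimate I take over teal's remaining sum at the same time, 45.9%, which gives c = 54.1%, though teal holds more catalyst than the flask. Splitting that sum by s leaves 29.8% right-handed and 16.1% left-handed, so eS = 29.8% and eP = 33.1%.

The forecast gives c 53.8% (52.5% to 55%), eP 34.5% (31% to 37%) and eS 31% (28% to 36%), reasoning “so the catalyst doesn't drive conversion”. My three numbers differ from its centres but lie inside its ranges.

The flask gives c 54.5%, eP 31.6% and eS 29.6%.

    reagent + right-handed substrate → right-handed product (k = 2.70 × 10⁻⁶ M⁻¹ s⁻¹)
    reagent + left-handed substrate → left-handed product (k = 6.90 × 10⁻⁶ M⁻¹ s⁻¹)
    left-handed substrate + racemization catalyst ⇌ right-handed substrate + racemization catalyst, rate k3*[racemization catalyst]*[left-handed substrate] forward; the back reaction follows from the equilibrium constant (k = 0.00150 M⁻¹ s⁻¹)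
    racemization catalyst + added ligand ⇌ idle complex, settled at all times (K = 190 M⁻¹)
    racemization catalyst ⇌ dormant form (K = 2.30, k = 5.50 × 10⁻⁶ s⁻¹)

At 0.780 d the left-handed substrate in the flask has a half-life of 1.3 d by its step to product, shorter than the 3.4 d of the right-handed substrate by its own step. At 2.50 d the flask holds 32% of its left-handed charge, less than the 59% of its right-handed charge, and s there is 2.16 against my 2.19. The neighbour flask charged with 0.42 M of reagent holds 40.8% of right-handed substrate, from which s gives 32.0% of left-handed substrate, and that neighbour holds 32.3%.

The runs were computed with constants of no real substance; the scatter is artificial.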